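The flask holds 0.500 equiv of reagent on 5.0 × 10⁻⁴ M of substrate with 1.7 mol% of free catalyst, and the product is wanted at 40 s, 3.0 min and 12 min.

| flask | substrate | reagent | free catalyst | remark | time |
|---|---|---|---|---|---|
| dusk | 5.0 × 10⁻⁴ M | 0.34 equiv | 1.7 mol% | run made earlier |  |
| dawn | 5.0 × 10⁻⁴ M | 0.75 equiv | 1.7 mol% | run made earlier |  |
| flask | 5.0 × 10⁻⁴ M | 0.500 equiv | 1.7 mol% |  | 12 min |

- dusk (time / min: product / %): 1.00: 25.9; 2.50: 33.4; 6.00: 33.8; 15.0: 33.7
- dawn (time / min: product / %): 1.00: 43.9; 2.50: 69.6; 6.00: 74.6; 15.0: 74.9

(readings scatter by 0.3 percentage points)

- for by-product the idle adduct is counted in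
- steps under discussion: substrate + catalyst intermediate B -> catalyst intermediate C; reagent + by-product <-> idle adduct; catalyst intermediate C -> free catalyst + product; reagent + free catalyst <-> catalyst intermediate A; catalyst intermediate A -> by-product + catalyst intermediate B

- amount of product in percent of the substrate charged, at 40 s, 3.0 min and 12 min

Dawn carries 2.21 times the reagent of dusk and ends with 2.22 times the product, yet at 1.00 min it shows just 1.69 times the product. Each plateau equals the reagent charged, within the scatter, so the distance G of product below its plateau can be followed in each run:

dawn: G falls from 31 percentage points to 5.3 points in 1.50 min, so h = 0.589 min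

dusk: G falls from 7.9 points to 0.4 points in 1.50 min, so h = 0.349 min

Here h is the gap half-life, the time in which G halves. Both values are readings, and the dusk value rests on a last gap close to the scatter. Dusk's h reads shorter than dawn's, so dusk stood nearer its plateau at the first reading, which clears up the early ratio.

For the flask, the plateau scales to 49.9%. Counted from the start with dawn's h, which is longer than dusk's, this reckoning gives:

40 s: 27.2%

3.0 min: 48.5%

12 min: 20.4 half-lives, so the plateau

The forecast gives 24.5%, 49.1% and 49.9%, holding that “Reagent is therefore limiting and consumed essentially completely”. It stands lower at the first time and higher at the second.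

The flask gives 25.6%, 49.3% and 50.0%, so the forecast holds within the tolerance of the question.

    substrate + catalyst intermediate B → catalyst intermediate C (k = 5000 M⁻¹ s⁻¹)
    reagent + by-product ⇌ idle adduct, settled at all times (K = 1400 M⁻¹)
    catalyst intermediate C → free catalyst + product (k = 1.90 s⁻¹)
    reagent + free catalyst ⇌ catalyst intermediate A (K = 3700 M⁻¹, k = 7000 M⁻¹ s⁻¹)
    catalyst intermediate A → by-product + catalyst intermediate B (k = 3.60 s⁻¹)

Between 40 s and 3.0 min the flask's G falls from 24 points to 0.7 points, so its h is 0.455 min, longer than dusk's and shorter than dawn's, and 12 min spans 26.4 such half-lives. The plateau of this flask is due to the wearing away of reagent, the limiting reagent: the same flask with that wearing away removed reaches 100% of product against 50.0%, a difference of 50 points.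

All runs stem from a simulated flask from invented constants, noise included.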